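**Plan**
- Retrosynthesis: the three silyl ethers and a boron placeholder on C7' are removed first; then the C7'–C8' bond is cut, between the benzylic CH2 of the central 3,5-dimethoxy-4-oxyphenyl ring (ring B) and the methyl-bearing C8'.
- Enabling feature: C7' is a benzylic carbon on ring B. As its O-carbamate it can be lithiated to an α-oxybenzyl carbanion that takes the secondary carbon C8' over from boron in a 1,2-metallate shift; the boron left on C7' is then exchanged for hydrogen.
- Eastern fragment (ring A, C7, C8, C8'): the chain is grown on boron from the ring A aryllithium by one CH2 insertion and two successive insertions of an (R)-1-lithioethyl carbenoid (first as the N,N-diisopropylcarbamate, then as the 2,4,6-triisopropylbenzoate for the more hindered secondary boronic ester), so one chiral diamine, (+)-sparteine, sets C8 and C8'.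
- Western fragment (rings B and C): C8'' comes from ethyl (S)-lactate by Mitsunobu inversion with syringaldehyde, ring C enters as a Grignard reagent on a Weinreb amide, and C7'' is set by chelation-controlled reduction.
- Forward order: steps 1–4 eastern boronic ester, steps 5–11 western carbamate, step 12 union, step 13 protodeboronation, step 14 desilylation; no ring is formed.

Key step: step 12

Remark: (+)-sparteine, ethyl N,N-di(propan-2-yl)carbamate, ethyl 2,4,6-tri(propan-2-yl)benzoate and 2-(bromomethyl)-4,4,5,5-tetramethyl-1,3,2-dioxaborolane are taken as purchasable; locants follow the target name (ring A on C7, ring B on C7', ring C on C7'').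

**Route**

Step 1
Reactants: 1 4-bromo-2-methoxyphenol
Product: 2 (4-bromo-2-methoxyphenoxy)tri(propan-2-yl)silane
Conditions: TIPSCl, imidazole, DMF, rt
Reagents that add atoms: chlorotri(propan-2-yl)silane (TIPSCl), CC(C)[Si](Cl)(C(C)C)C(C)C
Why: Imidazole-promoted silylation of the phenol; the bulky TIPS ether is chosen to survive the aryllithium, Grignard and sBuLi steps.

Step 2
Reactants: 2 (4-bromo-2-methoxyphenoxy)tri(propan-2-yl)silane
Product: 5 2-({3-methoxy-4-[tri(propan-2-yl)silyloxy]phenyl}methyl)-4,4,5,5-tetramethyl-1,3,2-dioxaborolane, via aryllithium 3 (not isolated), via bromomethyl boronate complex 4 (not isolated)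
Conditions: nBuLi, THF, −78 °C; then BrCH2Bpin, −78 °C → rt
Reagents that add atoms: 2-(bromomethyl)-4,4,5,5-tetramethyl-1,3,2-dioxaborolane, BrCB1OC(C)(C)C(C)(C)O1
Why: Bromine–lithium exchange gives aryllithium 3, which adds to boron of the bromomethyl boronic ester, and boronate 4 undergoes 1,2-aryl migration with loss of bromide on warming (Matteson homologation) to give the benzylic boronic ester that carries C7.

Step 3
Reactants: 5 2-({3-methoxy-4-[tri(propan-2-yl)silyloxy]phenyl}methyl)-4,4,5,5-tetramethyl-1,3,2-dioxaborolane; 6 ethyl N,N-di(propan-2-yl)carbamate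
Product: 9 2-[(2S)-1-{3-methoxy-4-[tri(propan-2-yl)silyloxy]phenyl}propan-2-yl]-4,4,5,5-tetramethyl-1,3,2-dioxaborolane, via lithiated carbamate 7 (not isolated), via boronate complex 8 (not isolated)
Conditions: 6, sBuLi, (+)-sparteine, Et2O, −78 °C; then 5, −78 °C; then MgBr2·OEt2, Et2O, reflux
Reagents that add atoms: none
Why: Sparteine-mediated enantioselective deprotonation of the O-ethyl group (sBuLi/(+)-sparteine removes the pro-R hydrogen) gives the configurationally stable (R)-1-lithioethyl carbamate 7, which adds to boron of 5 with retention to give boronate 8, and on heating with MgBr2 the benzyl group migrates anti-periplanar to the departing carbamate with inversion at the carbenoid carbon (reagent-controlled lithiation–borylation homologation, a Matteson-type 1,2-metallate rearrangement), which should set C8 as S.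

Step 4
Reactants: 9 2-[(2S)-1-{3-methoxy-4-[tri(propan-2-yl)silyloxy]phenyl}propan-2-yl]-4,4,5,5-tetramethyl-1,3,2-dioxaborolane; 10 ethyl 2,4,6-tri(propan-2-yl)benzoate
Product: 13 2-[(2S,3S)-4-{3-methoxy-4-[tri(propan-2-yl)silyloxy]phenyl}-3-methylbutan-2-yl]-4,4,5,5-tetramethyl-1,3,2-dioxaborolane, via lithiated benzoate 11 (not isolated), via boronate complex 12 (not isolated)
Conditions: 10, sBuLi, (+)-sparteine, Et2O, −78 °C; then 9, −78 °C → 35 °C
Reagents that add atoms: none
Why: The same sparteine-mediated deprotonation applied to the O-ethyl group of the triisopropylbenzoate gives the (R)-lithiated benzoate 11, whose better leaving group lets the hindered secondary boronic ester 9 form boronate 12 and rearrange without reversal; the secondary carbon C8 migrates with retention and the new boron-bearing carbon C8' is fixed by the carbenoid with inversion (lithiation–borylation homologation), which should give the (2S,3S) array that maps onto 8S,8'R of the target once boron is replaced by C7'.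

Step 5
Reactants: 14 4-hydroxy-3,5-dimethoxybenzaldehyde (syringaldehyde); 15 ethyl (2S)-2-hydroxypropanoate (ethyl (S)-lactate)
Product: 16 ethyl (2R)-2-(4-formyl-2,6-dimethoxyphenoxy)propanoate
Conditions: PPh3, DIAD, THF, 0 °C → rt
Reagents that add atoms: none
Why: Mitsunobu reaction: the acidic, aldehyde-activated phenol displaces the activated secondary hydroxyl of the lactate by SN2 with inversion, which turns the (S) carbinol carbon into the (R)-configured C8''.

Step 6
Reactants: 16 ethyl (2R)-2-(4-formyl-2,6-dimethoxyphenoxy)propanoate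
Product: 17 ethyl (2R)-2-[4-(hydroxymethyl)-2,6-dimethoxyphenoxy]propanoate
Conditions: NaBH4 (substoichiometric), EtOH, −10 °C; AcOH quench
Reagents that add atoms: none
Why: Borohydride reduces the aromatic aldehyde much faster than the ester at low temperature (chemoselective carbonyl reduction), giving the benzylic alcohol carbon that will become C7'.

Step 7
Reactants: 17 ethyl (2R)-2-[4-(hydroxymethyl)-2,6-dimethoxyphenoxy]propanoate
Product: 18 ethyl (2R)-2-[4-({[di(propan-2-yl)carbamoyl]oxy}methyl)-2,6-dimethoxyphenoxy]propanoate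
Conditions: iPr2NCOCl, Et3N, CH2Cl2, reflux
Reagents that add atoms: N,N-di(propan-2-yl)carbamoyl chloride, CC(C)N(C(C)C)C(Cl)=O
Why: O-Carbamoylation of the primary benzylic alcohol installs the N,N-diisopropylcarbamate, the directing and leaving group of the key step, under conditions too weakly basic to epimerise C8''.

Step 8
Reactants: 18 ethyl (2R)-2-[4-({[di(propan-2-yl)carbamoyl]oxy}methyl)-2,6-dimethoxyphenoxy]propanoate
Product: 19 [4-({(2R)-1-[methoxy(methyl)amino]-1-oxopropan-2-yl}oxy)-3,5-dimethoxyphenyl]methyl N,N-di(propan-2-yl)carbamate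
Conditions: MeNHOMe·HCl, iPrMgCl, THF, −20 °C
Reagents that add atoms: N,O-dimethylhydroxylamine hydrochloride, CNOC.Cl
Why: Aminolysis of the ester by the magnesium amide generated from MeNHOMe·HCl and iPrMgCl gives the N-methoxy-N-methylamide (Weinreb amide formation), the hindered carbamate being inert to these reagents at low temperature.

Step 9
Reactants: 19 [4-({(2R)-1-[methoxy(methyl)amino]-1-oxopropan-2-yl}oxy)-3,5-dimethoxyphenyl]methyl N,N-di(propan-2-yl)carbamate; 2 (4-bromo-2-methoxyphenoxy)tri(propan-2-yl)silane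
Product: 21 [3,5-dimethoxy-4-({(2R)-1-{3-methoxy-4-[tri(propan-2-yl)silyloxy]phenyl}-1-oxopropan-2-yl}oxy)phenyl]methyl N,N-di(propan-2-yl)carbamate, via aryl Grignard reagent 20 (not isolated)
Conditions: 2, Mg, THF, rt; then 19, 0 °C; aq. NH4Cl
Reagents that add atoms: none
Why: Weinreb ketone synthesis: the aryl Grignard reagent from 2 adds once to the N-methoxy-N-methylamide and the ketone is released only on mild acidic work-up, which limits over-addition and enolisation at C8''.

Step 10
Reactants: 21 [3,5-dimethoxy-4-({(2R)-1-{3-methoxy-4-[tri(propan-2-yl)silyloxy]phenyl}-1-oxopropan-2-yl}oxy)phenyl]methyl N,N-di(propan-2-yl)carbamate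
Product: 22 [4-({(1S,2R)-1-hydroxy-1-{3-methoxy-4-[tri(propan-2-yl)silyloxy]phenyl}propan-2-yl}oxy)-3,5-dimethoxyphenyl]methyl N,N-di(propan-2-yl)carbamate
Conditions: Zn(BH4)2, Et2O, −30 → 0 °C
Reagents that add atoms: none
Why: Chelation-controlled (Cram chelate) reduction: zinc bridges the carbonyl oxygen and the α-aryloxy oxygen, hydride enters from the face of the chelate that carries H and not CH3 at C8'', and this should set C7'' as S (erythro) under non-basic conditions.

Step 11
Reactants: 22 [4-({(1S,2R)-1-hydroxy-1-{3-methoxy-4-[tri(propan-2-yl)silyloxy]phenyl}propan-2-yl}oxy)-3,5-dimethoxyphenyl]methyl N,N-di(propan-2-yl)carbamate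
Product: 23 [4-({(1S,2R)-1-[tert-butyl(dimethyl)silyloxy]-1-{3-methoxy-4-[tri(propan-2-yl)silyloxy]phenyl}propan-2-yl}oxy)-3,5-dimethoxyphenyl]methyl N,N-di(propan-2-yl)carbamate
Conditions: TBSOTf, 2,6-lutidine, CH2Cl2, 0 °C
Reagents that add atoms: tert-butyldimethylsilyl trifluoromethanesulfonate, CC(C)(C)[Si](C)(C)OS(=O)(=O)C(F)(F)F
Why: Silylation of the hindered secondary benzylic alcohol with the silyl triflate and 2,6-lutidine removes the only acidic O–H before the organolithium step and gives a group that fluoride takes off at the end.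

Step 12
Reactants: 23 [4-({(1S,2R)-1-[tert-butyl(dimethyl)silyloxy]-1-{3-methoxy-4-[tri(propan-2-yl)silyloxy]phenyl}propan-2-yl}oxy)-3,5-dimethoxyphenyl]methyl N,N-di(propan-2-yl)carbamate; 13 2-[(2S,3S)-4-{3-methoxy-4-[tri(propan-2-yl)silyloxy]phenyl}-3-methylbutan-2-yl]-4,4,5,5-tetramethyl-1,3,2-dioxaborolane
Product: 26 benzylic pinacol boronic ester: the 4-O-TIPS 4''-O-TIPS 7''-O-TBS ether of the target carrying 4,4,5,5-tetramethyl-1,3,2-dioxaborolan-2-yl on C7' (both C7' epimers), via lithiated carbamate 24 (not isolated), via boronate complex 25 (not isolated)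
Conditions: sBuLi, TMEDA, Et2O, −78 °C; then 13, −78 °C; then MgBr2/MeOH, −78 °C → rt
Reagents that add atoms: none
Why: sBuLi, held by the carbamate carbonyl, removes one of the two C7' benzylic hydrogens on ring B to give the dipole-stabilised α-oxybenzyllithium 24, which adds to boron of 13 to form boronate 25; on warming with MgBr2/MeOH the carbon C8' migrates from boron to C7' anti-periplanar to the departing carbamate (1,2-metallate rearrangement). The closest known reaction type is the lithiation–borylation homologation of secondary alkyl pinacol boronic esters with lithiated primary benzylic carbamates. No ring is closed. The migrating carbon C8' moves with retention, so the (2S,3S) array of 13 becomes the 8S,8'R array of the target (the change of descriptor at C8' is only a change of priorities), while the new boron-bearing center C7' is not controlled and need not be, because step 13 replaces boron by hydrogen. The step needs deprotonation at C7' only, in the presence of the benzylic C7''–H, the ring hydrogens next to methoxy groups and three silyl ethers, which the complex-induced proximity effect of the carbamate, the low temperature and the bulk of the TIPS and TBS groups should secure; it also needs migration to outrun reversal of boronate formation, which the benzylic position of the leaving group and the magnesium salt should secure.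

Step 13
Reactants: 26 benzylic pinacol boronic ester (both C7' epimers)
Product: 28 4-O-TIPS 4''-O-TIPS 7''-O-TBS ether of the target (7''S,8S,8'R,8''R), via phenyl boronate complex 27 (not isolated)
Conditions: PhLi, THF, −78 → 0 °C; then Ir[dF(CF3)ppy]2(dtbbpy)PF6 (cat.), PhSH (cat.), MeOH/acetone, blue LEDs, rt
Reagents that add atoms: none
Why: Photoredox protodeboronation: phenyllithium converts the boronic ester into boronate 27, single-electron oxidation by the excited iridium photocatalyst cleaves the C7'–B bond to a benzylic radical stabilised by ring B, and hydrogen-atom transfer from the thiol leaves the C7' CH2 group, which erases the uncontrolled center and touches no other stereocenter.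

Step 14
Reactants: 28 4-O-TIPS 4''-O-TIPS 7''-O-TBS ether of the target
Product: 29 (+)-(7''S,8S,8'R,8''R)-4,4''-dihydroxy-3,3',3'',5'-tetramethoxy-4',8''-oxy-8,8'-sesquineolignan-7''-ol
Conditions: TBAF, AcOH, THF, 0 °C → rt
Reagents that add atoms: none
Why: Fluoride-mediated cleavage of the two aryl TIPS ethers and the benzylic TBS ether (global desilylation), buffered with acetic acid so that the free 4-hydroxybenzylic alcohol of ring C is not exposed to strong base.

**Compound list**

1 | 4-bromo-2-methoxyphenol | COc1cc(Br)ccc1O | starting material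
2 | (4-bromo-2-methoxyphenoxy)tri(propan-2-yl)silane | COc1cc(Br)ccc1O[Si](C(C)C)(C(C)C)C(C)C | intermediate
3 | {3-methoxy-4-[tri(propan-2-yl)silyloxy]phenyl}lithium (formed in the flask) | COc1cc([Li])ccc1O[Si](C(C)C)(C(C)C)C(C)C | intermediate
4 | lithium (bromomethyl){3-methoxy-4-[tri(propan-2-yl)silyloxy]phenyl}(pinacolato)borate (formed in the flask) | [Li+].COc1cc([B-]2(CBr)OC(C)(C)C(C)(C)O2)ccc1O[Si](C(C)C)(C(C)C)C(C)C | intermediate
5 | 2-({3-methoxy-4-[tri(propan-2-yl)silyloxy]phenyl}methyl)-4,4,5,5-tetramethyl-1,3,2-dioxaborolane | COc1cc(CB2OC(C)(C)C(C)(C)O2)ccc1O[Si](C(C)C)(C(C)C)C(C)C | intermediate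
6 | ethyl N,N-di(propan-2-yl)carbamate | CCOC(=O)N(C(C)C)C(C)C | starting material
7 | (1R)-1-lithioethyl N,N-di(propan-2-yl)carbamate (formed in the flask as its (+)-sparteine complex) | C[C@@H]([Li])OC(=O)N(C(C)C)C(C)C | intermediate
8 | lithium boronate complex of 5 and 7 (formed in the flask) | [Li+].COc1cc(C[B-]2([C@H](C)OC(=O)N(C(C)C)C(C)C)OC(C)(C)C(C)(C)O2)ccc1O[Si](C(C)C)(C(C)C)C(C)C | intermediate
9 | 2-[(2S)-1-{3-methoxy-4-[tri(propan-2-yl)silyloxy]phenyl}propan-2-yl]-4,4,5,5-tetramethyl-1,3,2-dioxaborolane | COc1cc(C[C@H](C)B2OC(C)(C)C(C)(C)O2)ccc1O[Si](C(C)C)(C(C)C)C(C)C | intermediate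
10 | ethyl 2,4,6-tri(propan-2-yl)benzoate | CCOC(=O)c1c(C(C)C)cc(C(C)C)cc1C(C)C | starting material
11 | (1R)-1-lithioethyl 2,4,6-tri(propan-2-yl)benzoate (formed in the flask as its (+)-sparteine complex) | C[C@@H]([Li])OC(=O)c1c(C(C)C)cc(C(C)C)cc1C(C)C | intermediate
12 | lithium boronate complex of 9 and 11 (formed in the flask) | [Li+].COc1cc(C[C@H](C)[B-]2([C@H](C)OC(=O)c3c(C(C)C)cc(C(C)C)cc3C(C)C)OC(C)(C)C(C)(C)O2)ccc1O[Si](C(C)C)(C(C)C)C(C)C | intermediate
13 | 2-[(2S,3S)-4-{3-methoxy-4-[tri(propan-2-yl)silyloxy]phenyl}-3-methylbutan-2-yl]-4,4,5,5-tetramethyl-1,3,2-dioxaborolane (eastern fragment) | COc1cc(C[C@H](C)[C@H](C)B2OC(C)(C)C(C)(C)O2)ccc1O[Si](C(C)C)(C(C)C)C(C)C | intermediate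
14 | 4-hydroxy-3,5-dimethoxybenzaldehyde (syringaldehyde) | COc1cc(C=O)cc(OC)c1O | starting material
15 | ethyl (2S)-2-hydroxypropanoate (ethyl (S)-lactate) | C[C@H](O)C(=O)OCC | starting material
16 | ethyl (2R)-2-(4-formyl-2,6-dimethoxyphenoxy)propanoate | CCOC(=O)[C@@H](C)Oc1c(OC)cc(C=O)cc1OC | intermediate
17 | ethyl (2R)-2-[4-(hydroxymethyl)-2,6-dimethoxyphenoxy]propanoate | CCOC(=O)[C@@H](C)Oc1c(OC)cc(CO)cc1OC | intermediate
18 | ethyl (2R)-2-[4-({[di(propan-2-yl)carbamoyl]oxy}methyl)-2,6-dimethoxyphenoxy]propanoate | CCOC(=O)[C@@H](C)Oc1c(OC)cc(COC(=O)N(C(C)C)C(C)C)cc1OC | intermediate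
19 | [4-({(2R)-1-[methoxy(methyl)amino]-1-oxopropan-2-yl}oxy)-3,5-dimethoxyphenyl]methyl N,N-di(propan-2-yl)carbamate | CON(C)C(=O)[C@@H](C)Oc1c(OC)cc(COC(=O)N(C(C)C)C(C)C)cc1OC | intermediate
20 | bromo{3-methoxy-4-[tri(propan-2-yl)silyloxy]phenyl}magnesium (formed in the flask) | COc1cc([Mg]Br)ccc1O[Si](C(C)C)(C(C)C)C(C)C | intermediate
21 | [3,5-dimethoxy-4-({(2R)-1-{3-methoxy-4-[tri(propan-2-yl)silyloxy]phenyl}-1-oxopropan-2-yl}oxy)phenyl]methyl N,N-di(propan-2-yl)carbamate | CC(C)N(C(C)C)C(=O)OCc1cc(OC)c(O[C@H](C)C(=O)c2ccc(O[Si](C(C)C)(C(C)C)C(C)C)c(OC)c2)c(OC)c1 | intermediate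
22 | [4-({(1S,2R)-1-hydroxy-1-{3-methoxy-4-[tri(propan-2-yl)silyloxy]phenyl}propan-2-yl}oxy)-3,5-dimethoxyphenyl]methyl N,N-di(propan-2-yl)carbamate | CC(C)N(C(C)C)C(=O)OCc1cc(OC)c(O[C@H](C)[C@@H](O)c2ccc(O[Si](C(C)C)(C(C)C)C(C)C)c(OC)c2)c(OC)c1 | intermediate
23 | [4-({(1S,2R)-1-[tert-butyl(dimethyl)silyloxy]-1-{3-methoxy-4-[tri(propan-2-yl)silyloxy]phenyl}propan-2-yl}oxy)-3,5-dimethoxyphenyl]methyl N,N-di(propan-2-yl)carbamate (western fragment) | CC(C)N(C(C)C)C(=O)OCc1cc(OC)c(O[C@H](C)[C@@H](O[Si](C)(C)C(C)(C)C)c2ccc(O[Si](C(C)C)(C(C)C)C(C)C)c(OC)c2)c(OC)c1 | intermediate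
24 | 23 lithiated at the benzylic carbon C7' (formed in the flask) | CC(C)N(C(C)C)C(=O)OC([Li])c1cc(OC)c(O[C@H](C)[C@@H](O[Si](C)(C)C(C)(C)C)c2ccc(O[Si](C(C)C)(C(C)C)C(C)C)c(OC)c2)c(OC)c1 | intermediate
25 | lithium boronate complex of 24 and 13 (formed in the flask) | [Li+].COc1cc(C[C@H](C)[C@H](C)[B-]2(C(OC(=O)N(C(C)C)C(C)C)c3cc(OC)c(O[C@H](C)[C@@H](O[Si](C)(C)C(C)(C)C)c4ccc(O[Si](C(C)C)(C(C)C)C(C)C)c(OC)c4)c(OC)c3)OC(C)(C)C(C)(C)O2)ccc1O[Si](C(C)C)(C(C)C)C(C)C | intermediate
26 | 4-O-TIPS 4''-O-TIPS 7''-O-TBS ether of the target carrying 4,4,5,5-tetramethyl-1,3,2-dioxaborolan-2-yl on C7' (both C7' epimers) | COc1cc(C[C@H](C)[C@H](C)C(B2OC(C)(C)C(C)(C)O2)c2cc(OC)c(O[C@H](C)[C@@H](O[Si](C)(C)C(C)(C)C)c3ccc(O[Si](C(C)C)(C(C)C)C(C)C)c(OC)c3)c(OC)c2)ccc1O[Si](C(C)C)(C(C)C)C(C)C | intermediate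
27 | lithium phenyl boronate complex of 26 (formed in the flask) | [Li+].COc1cc(C[C@H](C)[C@H](C)C([B-]2(c3ccccc3)OC(C)(C)C(C)(C)O2)c2cc(OC)c(O[C@H](C)[C@@H](O[Si](C)(C)C(C)(C)C)c3ccc(O[Si](C(C)C)(C(C)C)C(C)C)c(OC)c3)c(OC)c2)ccc1O[Si](C(C)C)(C(C)C)C(C)C | intermediate
28 | 4-O-TIPS 4''-O-TIPS 7''-O-TBS ether of the target (7''S,8S,8'R,8''R) | COc1cc(C[C@H](C)[C@H](C)Cc2cc(OC)c(O[C@H](C)[C@@H](O[Si](C)(C)C(C)(C)C)c3ccc(O[Si](C(C)C)(C(C)C)C(C)C)c(OC)c3)c(OC)c2)ccc1O[Si](C(C)C)(C(C)C)C(C)C | intermediate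
29 | (+)-(7''S,8S,8'R,8''R)-4,4''-dihydroxy-3,3',3'',5'-tetramethoxy-4',8''-oxy-8,8'-sesquineolignan-7''-ol | COc1cc(C[C@H](C)[C@H](C)Cc2cc(OC)c(O[C@H](C)[C@@H](O)c3ccc(O)c(OC)c3)c(OC)c2)ccc1O | target

**Count and risks**

Total step count: 14. Longest linear sequence: 10 steps (steps 5–14, from syringaldehyde and ethyl (S)-lactate).

Most likely to fail:

1. Step 12. Deprotonation may not stay at C7' (metalation at the benzylic C7''–H or on a ring), or boronate formation with the branched secondary boronic ester may revert before the 1,2-shift. The fallback sets out from 23 and 13 and comes back at 28, so step 13 is then not needed. LiAlH4 (THF, 0 °C → rt) should cleave the carbamate of 23 to the benzylic alcohol F1. MnO2 (CH2Cl2) should oxidise it to the benzaldehyde F2, and TsNHNH2 (MeOH) should give the N-tosylhydrazone F3. In parallel, NaIO4/NH4OAc (acetone/H2O) should free the boronic acid F4 from 13. Heating F3 and F4 with K2CO3 in dioxane (110 °C) should give 28 by metal-free reductive coupling of a tosylhydrazone with a boronic acid: the diazo compound formed from F3 adds to boron, C8' migrates with retention as N2 leaves, and the benzylic boronic acid so formed loses boron under the basic conditions.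

2. Step 13. Phenyllithium may add poorly to the crowded boron on C7', or the electron-rich benzylic radical may be oxidised further and captured by methanol instead of being reduced. The fallback sets out from 26 and comes back at 28. NaBO3·4H2O (THF/H2O) should oxidise the C–B bond with retention to the benzylic alcohol F5. PhOC(S)Cl (pyridine, DMAP, CH2Cl2) should give the O-phenyl thionocarbonate F6, and Bu3SnH/AIBN (toluene, 90 °C) should remove the oxygen by Barton–McCombie deoxygenation to give 28.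

3. Step 10. Hydride delivery may show poor facial selectivity if the crowded aryl ether oxygen binds zinc only weakly, and enolisation of the α-aryloxy ketone would erode C8''. The fallback sets out from 21 and comes back at 22. A non-chelating reduction (NaBH4, 15-crown-5, MeOH, −40 °C) should follow the Felkin–Anh course to the threo (1R,2R) alcohol F7. Mitsunobu inversion at C7'' with chloroacetic acid (PPh3, DIAD, toluene) should give the (1S,2R) chloroacetate F8, and Et3N in MeOH should cleave it to 22.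

Further compounds
F1 | step 12 | [4-({(1S,2R)-1-[tert-butyl(dimethyl)silyloxy]-1-{3-methoxy-4-[tri(propan-2-yl)silyloxy]phenyl}propan-2-yl}oxy)-3,5-dimethoxyphenyl]methanol | OCc1cc(OC)c(O[C@H](C)[C@@H](O[Si](C)(C)C(C)(C)C)c2ccc(O[Si](C(C)C)(C(C)C)C(C)C)c(OC)c2)c(OC)c1
F2 | step 12 | 4-({(1S,2R)-1-[tert-butyl(dimethyl)silyloxy]-1-{3-methoxy-4-[tri(propan-2-yl)silyloxy]phenyl}propan-2-yl}oxy)-3,5-dimethoxybenzaldehyde | O=Cc1cc(OC)c(O[C@H](C)[C@@H](O[Si](C)(C)C(C)(C)C)c2ccc(O[Si](C(C)C)(C(C)C)C(C)C)c(OC)c2)c(OC)c1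
F3 | step 12 | (E)-N-tosylhydrazone of aldehyde F2 | Cc1ccc(S(=O)(=O)N/N=C/c2cc(OC)c(O[C@H](C)[C@@H](O[Si](C)(C)C(C)(C)C)c3ccc(O[Si](C(C)C)(C(C)C)C(C)C)c(OC)c3)c(OC)c2)cc1
F4 | step 12 | [(2S,3S)-4-{3-methoxy-4-[tri(propan-2-yl)silyloxy]phenyl}-3-methylbutan-2-yl]boronic acid | COc1cc(C[C@H](C)[C@H](C)B(O)O)ccc1O[Si](C(C)C)(C(C)C)C(C)C
F5 | step 13 | 7'-hydroxy derivative of the 4-O-TIPS 4''-O-TIPS 7''-O-TBS ether of the target (both C7' epimers) | COc1cc(C[C@H](C)[C@H](C)C(O)c2cc(OC)c(O[C@H](C)[C@@H](O[Si](C)(C)C(C)(C)C)c3ccc(O[Si](C(C)C)(C(C)C)C(C)C)c(OC)c3)c(OC)c2)ccc1O[Si](C(C)C)(C(C)C)C(C)C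
F6 | step 13 | O-phenyl thionocarbonate of alcohol F5 (both C7' epimers) | COc1cc(C[C@H](C)[C@H](C)C(OC(=S)Oc2ccccc2)c2cc(OC)c(O[C@H](C)[C@@H](O[Si](C)(C)C(C)(C)C)c3ccc(O[Si](C(C)C)(C(C)C)C(C)C)c(OC)c3)c(OC)c2)ccc1O[Si](C(C)C)(C(C)C)C(C)C
F7 | step 10 | [4-({(1R,2R)-1-hydroxy-1-{3-methoxy-4-[tri(propan-2-yl)silyloxy]phenyl}propan-2-yl}oxy)-3,5-dimethoxyphenyl]methyl N,N-di(propan-2-yl)carbamate | CC(C)N(C(C)C)C(=O)OCc1cc(OC)c(O[C@H](C)[C@H](O)c2ccc(O[Si](C(C)C)(C(C)C)C(C)C)c(OC)c2)c(OC)c1
F8 | step 10 | [4-({(1S,2R)-1-(2-chloroacetoxy)-1-{3-methoxy-4-[tri(propan-2-yl)silyloxy]phenyl}propan-2-yl}oxy)-3,5-dimethoxyphenyl]methyl N,N-di(propan-2-yl)carbamate | CC(C)N(C(C)C)C(=O)OCc1cc(OC)c(O[C@H](C)[C@@H](OC(=O)CCl)c2ccc(O[Si](C(C)C)(C(C)C)C(C)C)c(OC)c2)c(OC)c1
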